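**Remark:** positions are cited in germacrane/eudesmane numbering (ring carbons C1–C10; lactone carbons C11–C13; C14 = methyl on C10; C15 = methyl on C4). Commercial (−)-α-santonin is taken as the starting material.

## Analysis of the target

The target is a germacranolide: a ten-membered carbocycle (C1–C10) fused at C6–C7 to a butenolide (O–C12(=O)–C11=C7, a tetrasubstituted olefin) whose α-carbon C11 carries CH2OAc (C13). The ring also bears a trans C1–C10 epoxide, an acetate at C3 and an (E)-trisubstituted olefin C4=C5. There are four stereocentres: C1 (R), C10 (R), C3 (S) and C6 (R), i.e. 1β,10α-epoxy, 3β-OAc and 6α-O. The epoxide is the oxide of an (E)-C1=C10 olefin, and C3 and C6 are the two allylic centres that flank C4=C5. None of these centres sits in a small rigid ring, so they cannot be relayed by ordinary cyclic stereocontrol. The feature that decides the strategy is the six-carbon unit C1–C2–C3–C4–C5–C10: with oxygen on C3, methyls on C4 and C10, and the lactone oxygen on the neighbouring C6, it is ring A of santonin with the C5–C10 bond missing. Sensitive groups are the epoxide (transannular opening by C4=C5 under acid), the doubly allylic C6–H γ to the lactone carbonyl (base-induced epimerisation or furan formation), and the allylic 13-acetate on an acceptor olefin. The 1,5-diene intermediates can also undergo Cope rearrangement on heating and transannular cyclisation with acid. The hard parts are the medium ring with its (E)-trisubstituted olefin, the remote stereocentres, and the tetrasubstituted butenolide with oxidised C13.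

## Retrosynthetic reasoning

**14 ⇒ 13.** The C1–O and C10–O bonds are removed last. The (E)-C1=C10 olefin of 13 is the only electron-rich olefin, and its peripheral face in the crown conformer leads to the 1β,10α-oxide. The acid-labile epoxide therefore never has to survive another step.

**13 ⇒ 12 ⇒ 11.** The C3 acetate is traced to the C3 ketone of 11. The ketone is exactly what the key step leaves behind, and its 1,2-reduction sets C3 under control of the ten-membered ring conformation.

**11 ⇒ 10 ⇒ 9 (key disconnection).** The ten-membered ring is not closed at all; it is obtained by cutting the C5–C10 σ-bond of a trans-decalin. The C1=C10/C4=C5 diene with a C3 carbonyl in 11 is the desilylated, ring-opened form of the 3-silyloxy-cyclohexa-1,3-diene in 9 (C1=C2–C3(OSi)=C4, with sp3 C5 and C10). The forward reaction has to open this diene by a photochemical conrotatory 6π process to triene 10 and then remove the central C2=C3 bond by desilylation. Cutting here avoids any macrocyclisation, derives both olefin geometries from the trans ring fusion, and leaves the C3 oxygen in place. The precursor 9 is a rigid bicyclic lactone with all 17 carbons of 11.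

**9 ⇒ 8.** The silyl dienol ether comes from enone 8 by enolisation at C4, its only enolisable position.

**8 ⇒ 7 ⇒ 6 ⇒ 5.** The butenolide olefin C7=C11 and the C13–O bond are traced to the exocyclic C11=C13 olefin of 5 through diol 6 and its primary acetate 7. This is done before the ring expansion because the oxidant could not distinguish the ring olefins of the germacrane later.

**5 ⇒ 2.** C1=C2 and C11=C13 are both introduced in one double selenoxide elimination from the ketone/lactone bis-enolate of 2. Kinetic deprotonation fixes the ketone unsaturation on the C2 side.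

**2 ⇒ 1.** Hydrogenation of santonin 1 gives the trans-decalin. Santonin supplies all fifteen skeletal carbons, the C3 oxygen, the C12 carbonyl and the C6 stereocentre in the correct absolute configuration (its descriptor changes from S to R only because C7 later becomes sp2).

## Alternatives that were turned down

**Alternative 1:** (textbook) macrocyclisation at C5–C6. The forward key step would be an intramolecular Nozaki–Hiyama–Kishi coupling of the (E)-vinyl iodide/aldehyde A1, followed by lactonisation of the new C6 alkoxide onto the C12 ester. It was turned down for three reasons. The ten-membered ring must be closed against transannular strain at high dilution. C6 would be set only by 1,4-induction from C3 across a developing ring, with no reliable control element. A1 itself (a γ-oxo-enoate aldehyde, a tetrasubstituted enoate of defined geometry, a trisubstituted vinyl iodide and an epoxide) needs a long linear synthesis that costs more than the ring closure wins.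

**Alternative 2:** anionic oxy-Cope ring expansion. The C1–C6 bond of the divinylcyclohexenol A2 (vinyl adduct of isopiperitenone) would be broken and C8–C9 formed to give cyclodecadienone A3. It was turned down because C4=C5 lies inside the six-membered ring of A2 and is carried into A3 with cis geometry, whereas the target needs 4E. In addition A3 lacks the C3 oxygen, its C6 ketone must be reduced stereoselectively without a controlling element, and the vinyl partner would have to carry C11–C13.

**Alternative 3:** no skeletal bond formation; late C–H oxidation of costunolide A4. The key step would be C3 allylic oxidation towards 3β-acetoxycostunolide A5, followed by transposition of the exocyclic methylene lactone and epoxidation. It was turned down because allylic oxidants attack the methyl groups C14/C15 of the crown-shaped E,E-diene in preference to the poorly aligned ring C3–H bonds. The methylene-to-acetoxymethylbutenolide change also needs osmium or halogen electrophiles that cannot spare the two electron-rich ring olefins. The route would give up control over C3 and the lactone at once.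

Key step: step 7

## Route

**Step 1**
Reactants: 1 (−)-α-santonin
Product: 2 α-tetrahydrosantonin (3-oxo-4βH,5αH,11βH-eudesman-12,6α-olide; trans-decalin, 4α-Me, 10β-Me)
Conditions: H2 (1 atm), 10% Pd/C, EtOAc, 23 °C; then basic Al2O3 (C4 equilibration)
Reagents that add atoms: none
Why: Heterogeneous syn-hydrogenation of both enone olefins; hydrogen should reach C4=C5 from the α-face, opposite the axial C10 methyl, giving the trans ring fusion (5α-H) that step 7 needs. The C4 methyl settles equatorial (α) by enolisation; C4 becomes sp2 again in step 6, so its configuration is not critical.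

**Step 2**
Reactants: 2 α-tetrahydrosantonin
Product: 5 3-oxo-4βH,5αH-eudesma-1,11(13)-dien-12,6α-olide, via 2α,11β-bis(phenylseleno) ketolactone 3 (not isolated), via bis(selenoxide) 4 (not isolated)
Conditions: LDA (2.3 equiv), THF, −78 °C; PhSeCl (2.4 equiv), −78 °C; then 30% H2O2, pyridine, CH2Cl2, 0 → 23 °C
Reagents that add atoms: none
Why: Kinetic deprotonation gives the C2 ketone enolate (the less hindered CH2, not C4) and the C11 lactone enolate; double α-selenenylation and selenoxide syn-elimination then install C1=C2 and C11=C13 in one operation. The C11 selenide should enter on the β-face, anti to H7, so its selenoxide can only eliminate towards C13.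

**Step 3**
Reactants: 5 3-oxo-4βH,5αH-eudesma-1,11(13)-dien-12,6α-olide
Product: 6 11β,13-dihydroxy-3-oxo-4βH,5αH-eudesm-1-en-12,6α-olide
Conditions: OsO4 (2 mol %), NMO (1.2 equiv), acetone–H2O 8:1, 0 → 23 °C
Reagents that add atoms: osmium tetroxide O=[Os](=O)(=O)=O (catalytic oxygen carrier); N-methylmorpholine N-oxide C[N+]1([O-])CCOCC1; water O
Why: Catalytic osmium dihydroxylation should pick the unhindered 1,1-disubstituted exocyclic olefin over the cis-disubstituted enone C1=C2, whose β-carbon is neopentylic (next to quaternary C10). Attack on the β-face of the lactone, anti to axial H7, gives 11β-OH; this centre is removed again in step 5.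

**Step 4**
Reactants: 6 11β,13-dihydroxy-3-oxo-4βH,5αH-eudesm-1-en-12,6α-olide
Product: 7 13-acetoxy-11β-hydroxy-3-oxo-4βH,5αH-eudesm-1-en-12,6α-olide
Conditions: Ac2O (1.2 equiv), pyridine, CH2Cl2, 0 °C
Reagents that add atoms: acetic anhydride CC(=O)OC(C)=O
Why: Acylation of the primary C13 hydroxyl; the tertiary α-hydroxy-lactone OH does not react under these conditions.

**Step 5**
Reactants: 7 13-acetoxy-11β-hydroxy-3-oxo-4βH,5αH-eudesm-1-en-12,6α-olide
Product: 8 13-acetoxy-3-oxo-4βH,5αH-eudesma-1,7(11)-dien-12,6α-olide
Conditions: SOCl2 (2 equiv), pyridine, 0 °C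
Reagents that add atoms: none
Why: Chlorosulfite formation and pyridine-mediated anti E2 dehydration of the tertiary α-hydroxy lactone; the 11β-oxygen is antiperiplanar to H7α. Loss of H7 gives the conjugated tetrasubstituted C7=C11 butenolide rather than an enol acetate towards C13.

**Step 6**
Reactants: 8 13-acetoxy-3-oxo-4βH,5αH-eudesma-1,7(11)-dien-12,6α-olide
Product: 9 13-acetoxy-3-(tert-butyldimethylsilyloxy)-5αH-eudesma-1,3,7(11)-trien-12,6α-olide
Conditions: TBSOTf (1.1 equiv), Et3N (2.5 equiv), CH2Cl2, −78 → −30 °C
Reagents that add atoms: tert-butyldimethylsilyl trifluoromethanesulfonate CC(C)(C)[Si](C)(C)OS(=O)(=O)C(F)(F)F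
Why: Soft enolisation (silyl triflate/amine) of the enone at C4, its only enolisable position (axial H4β), gives the cross-conjugated 2-silyloxy-1,3-diene. Selectivity over γ-silylation of the butenolide rests on the much higher Lewis basicity of the enone carbonyl, low temperature and one equivalent of triflate.

**Step 7**
Reactants: 9 13-acetoxy-3-(tert-butyldimethylsilyloxy)-5αH-eudesma-1,3,7(11)-trien-12,6α-olide
Product: 11 13-acetoxy-3-oxogermacra-1(10)E,4E,7(11)-trien-12,6α-olide, via silyl trienol ether 10 (not isolated)
Conditions: hν (280–300 nm, quartz), degassed THF, −78 °C, to partial conversion; then TBAF (1.1 equiv), AcOH (1.5 equiv), −78 → −30 °C; recovered 8 is resilylated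
Reagents that add atoms: none
Why: Excitation of the silyloxydiene C1=C2–C3=C4 triggers conrotatory 6π-electrocyclic opening of the C5–C10 σ-bond, turning the trans-decalin into the ten-membered trienol silyl ether 10; fluoride then cleaves the O–Si bond and acetic acid protonates the dienolate at its α-carbon C2, giving the C3 ketone with C2H2. The closest known reaction type is the photochemical ring opening of trans-fused eudesma-1,3-dien-12,6-olides to (E,Z,E)-cyclodecatrienes that are trapped by low-temperature hydrogenation; here desilylation takes over the role of removing the central double bond. No ring is closed: the ten-membered ring is unveiled by opening the six-membered ring, so there is no macrocyclisation entropy or high dilution. No stereocentre is formed; C6 is untouched. The geometries of C1=C10 and C4=C5 are fixed by the conrotatory mode acting on the trans ring fusion (H5α, C14β), which turns C6 and C9 outward and should give E,E. Three selectivities are needed: only the diene should absorb at 280–300 nm, since the butenolide absorbs below 240 nm; the triene must not reclose thermally in the disrotatory sense to a cis-fused diene, which is why irradiation and fluoride quench are both run at −78 °C; and protonation must occur at C2 rather than C10, which the buffered kinetic conditions favour. Ketone 11 is taken on at once because its β,γ-olefin can move into conjugation.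

**Step 8**
Reactants: 11 13-acetoxy-3-oxogermacra-1(10)E,4E,7(11)-trien-12,6α-olide
Product: 12 13-acetoxy-3β-hydroxygermacra-1(10)E,4E,7(11)-trien-12,6α-olide
Conditions: NaBH4, CeCl3·7H2O, MeOH–THF, −78 °C
Reagents that add atoms: none
Why: Luche 1,2-reduction of the enone. In the crown conformer of the E,E-cyclodecadiene both methyl groups (C14, C15) project from the β-face, so hydride should add to the α-face of C3 and give the 3β-alcohol (3S). Lactone, acetate and the isolated olefin are inert at −78 °C.

**Step 9**
Reactants: 12 13-acetoxy-3β-hydroxygermacra-1(10)E,4E,7(11)-trien-12,6α-olide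
Product: 13 3β,13-diacetoxygermacra-1(10)E,4E,7(11)-trien-12,6α-olide
Conditions: Ac2O, pyridine, DMAP (cat.), CH2Cl2, 0 °C
Reagents that add atoms: acetic anhydride CC(=O)OC(C)=O
Why: Standard acylation of the secondary allylic alcohol with retention at C3.

**Step 10**
Reactants: 13 3β,13-diacetoxygermacra-1(10)E,4E,7(11)-trien-12,6α-olide
Product: 14 3β,13-diacetoxy-1β,10α-epoxygermacra-4E,7(11)-dien-12,6α-olide (CNP0294733.1)
Conditions: mCPBA (1.05 equiv), NaHCO3, CH2Cl2, 0 °C
Reagents that add atoms: 3-chloroperbenzoic acid OOC(=O)c1cccc(Cl)c1
Why: Prilezhaev epoxidation. C1=C10 is the only electron-rich olefin (C4=C5 is deactivated by two allylic C–O bonds, C7=C11 is conjugated to the lactone). Stereospecific syn addition to the E-olefin from the peripheral face of the crown conformer (C14 β) should give the trans 1β,10α-epoxide (1R,10R).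

## Compound list

1 | (−)-α-santonin (3-oxoeudesma-1,4-dien-12,6α-olide) | C[C@H]1[C@@H]2CC[C@@]3(C)C=CC(=O)C(C)=C3[C@H]2OC1=O | starting material
2 | α-tetrahydrosantonin (3-oxo-4βH,5αH,11βH-eudesman-12,6α-olide) | C[C@H]1[C@@H]2CC[C@@]3(C)CCC(=O)[C@@H](C)[C@@H]3[C@H]2OC1=O | intermediate
3 | 2α,11β-bis(phenylseleno)-3-oxo-4βH,5αH-eudesman-12,6α-olide | C[C@@]1([Se]c4ccccc4)[C@@H]2CC[C@@]3(C)C[C@@H]([Se]c5ccccc5)C(=O)[C@@H](C)[C@@H]3[C@H]2OC1=O | intermediate
4 | bis(selenoxide) of 3 | C[C@@]1([Se](=O)c4ccccc4)[C@@H]2CC[C@@]3(C)C[C@@H]([Se](=O)c5ccccc5)C(=O)[C@@H](C)[C@@H]3[C@H]2OC1=O | intermediate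
5 | 3-oxo-4βH,5αH-eudesma-1,11(13)-dien-12,6α-olide | C=C1[C@@H]2CC[C@@]3(C)C=CC(=O)[C@@H](C)[C@@H]3[C@H]2OC1=O | intermediate
6 | 11β,13-dihydroxy-3-oxo-4βH,5αH-eudesm-1-en-12,6α-olide | OC[C@@]1(O)[C@@H]2CC[C@@]3(C)C=CC(=O)[C@@H](C)[C@@H]3[C@H]2OC1=O | intermediate
7 | 13-acetoxy-11β-hydroxy-3-oxo-4βH,5αH-eudesm-1-en-12,6α-olide | CC(=O)OC[C@@]1(O)[C@@H]2CC[C@@]3(C)C=CC(=O)[C@@H](C)[C@@H]3[C@H]2OC1=O | intermediate
8 | 13-acetoxy-3-oxo-4βH,5αH-eudesma-1,7(11)-dien-12,6α-olide | CC(=O)OCC1=C2CC[C@@]3(C)C=CC(=O)[C@@H](C)[C@@H]3[C@H]2OC1=O | intermediate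
9 | 13-acetoxy-3-(tert-butyldimethylsilyloxy)-5αH-eudesma-1,3,7(11)-trien-12,6α-olide | CC(=O)OCC1=C2CC[C@@]3(C)C=CC(O[Si](C)(C)C(C)(C)C)=C(C)[C@@H]3[C@H]2OC1=O | intermediate
10 | 13-acetoxy-3-(tert-butyldimethylsilyloxy)germacra-1(10),2,4,7(11)-tetraen-12,6α-olide (1(10)E, 4E; C2=C3 cis in the ring) | CC(=O)OCC1=C2CC/C(C)=C/C=C(O[Si](C)(C)C(C)(C)C)\C(C)=C\[C@H]2OC1=O | intermediate
11 | 13-acetoxy-3-oxogermacra-1(10)E,4E,7(11)-trien-12,6α-olide | CC(=O)OCC1=C2CC/C(C)=C/CC(=O)/C(C)=C/[C@H]2OC1=O | intermediate
12 | 13-acetoxy-3β-hydroxygermacra-1(10)E,4E,7(11)-trien-12,6α-olide | CC(=O)OCC1=C2CC/C(C)=C/C[C@H](O)/C(C)=C/[C@H]2OC1=O | intermediate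
13 | 3β,13-diacetoxygermacra-1(10)E,4E,7(11)-trien-12,6α-olide | CC(=O)OCC1=C2CC/C(C)=C/C[C@H](OC(C)=O)/C(C)=C/[C@H]2OC1=O | intermediate
14 | 3β,13-diacetoxy-1β,10α-epoxygermacra-4E,7(11)-dien-12,6α-olide (1R,3S,6R,10R) | CC(=O)OCC1=C2CC[C@@]3(C)O[C@@H]3C[C@H](OC(C)=O)/C(C)=C/[C@H]2OC1=O | target

## Step count and least certain steps

Total step count: 10. Longest linear sequence: 10 steps (1 → 14).

**Step 7 (key step).** The photochemical opening is reversible and the triene itself absorbs, so conversion may stall at a photostationary state. Over-irradiation can divert material into secondary photoreactions (E/Z isomerisation, [1,5]-hydrogen shifts, a di-π-methane reaction across C4=C5/C7=C11). On warming, the triene can reclose thermally to a cis-fused diene. After desilylation the dienolate may be protonated at C10, or the β,γ-olefin may drift into conjugation. Fallback: setting out from 9 and irradiating to 10 as before, the cold solution is hydrogenated (H2, Raney Ni, −40 °C). This is the trapping mode established for such trienes; it saturates only the strained central C2=C3 bond and avoids any enolate, giving the 3-silyl ether F1 as C3 epimers. TBAF then gives the epimeric alcohols F2, and Dess–Martin oxidation converges both on 11, where the route is rejoined.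

**Step 6.** Competing γ-deprotonation and O-silylation of the butenolide at C6–H would form a 2-silyloxyfuran, erasing the C6 stereocentre and endangering the allylic acetate; amine attack on the acetoxymethyl butenolide is a further risk. Fallback: from 8, acid-catalysed enol silylation (BSTFA, TfOH cat., toluene, 23 °C), under which a lactone does not enolise, gives the trimethylsilyl dienol ether F3. Irradiation as in step 7 gives the trimethylsilyl trienol ether F4, and TBAF/AcOH returns to the route at 11.

**Step 3.** Chemoselectivity may be lost through osmylation of the enone C1=C2 alongside the exocyclic olefin, because both are electron-poor. Fallback: the order is changed so that no second olefin is present. From 2, the ketone/lactone bis-enolate (LDA, 2.3 equiv) is treated with PhSeSePh (1.1 equiv), which selenenylates only the more reactive lactone enolate, to give mono-selenide F5. NaIO4 gives selenoxide F6, which eliminates to the saturated keto α-methylene lactone F7. Dihydroxylation gives diol F8 and acetylation gives hydroxy acetate F9. IBX (DMSO, 70 °C) then introduces C1=C2 through the favoured C2 enol, and the route is rejoined at 7.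

**Step 8.** Facial selectivity of hydride addition may be poor, because the ten-membered ring can populate a second conformer in which C15 lies on the α-face; some 1,4-reduction is also possible. Fallback: from 11, if the 3α-alcohol F10 is formed, it is not recycled but inverted during acylation (PPh3, DIAD, AcOH, Mitsunobu reaction), which gives 13 directly and replaces step 9.

## Further compounds

F1 | step 7 | 13-acetoxy-3-(tert-butyldimethylsilyloxy)germacra-1(10)E,4E,7(11)-trien-12,6α-olide (C3 epimers) | CC(=O)OCC1=C2CC/C(C)=C/CC(O[Si](C)(C)C(C)(C)C)/C(C)=C/[C@H]2OC1=O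
F2 | step 7 | 13-acetoxy-3-hydroxygermacra-1(10)E,4E,7(11)-trien-12,6α-olide (C3 epimers) | CC(=O)OCC1=C2CC/C(C)=C/CC(O)/C(C)=C/[C@H]2OC1=O
F3 | step 6 | 13-acetoxy-3-(trimethylsilyloxy)-5αH-eudesma-1,3,7(11)-trien-12,6α-olide | CC(=O)OCC1=C2CC[C@@]3(C)C=CC(O[Si](C)(C)C)=C(C)[C@@H]3[C@H]2OC1=O
F4 | step 6 | 13-acetoxy-3-(trimethylsilyloxy)germacra-1(10),2,4,7(11)-tetraen-12,6α-olide (1(10)E, 4E; C2=C3 cis in the ring) | CC(=O)OCC1=C2CC/C(C)=C/C=C(O[Si](C)(C)C)\C(C)=C\[C@H]2OC1=O
F5 | step 3 | 11β-phenylseleno-3-oxo-4βH,5αH-eudesman-12,6α-olide | C[C@@]1([Se]c4ccccc4)[C@@H]2CC[C@@]3(C)CCC(=O)[C@@H](C)[C@@H]3[C@H]2OC1=O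
F6 | step 3 | selenoxide of F5 | C[C@@]1([Se](=O)c4ccccc4)[C@@H]2CC[C@@]3(C)CCC(=O)[C@@H](C)[C@@H]3[C@H]2OC1=O
F7 | step 3 | 3-oxo-4βH,5αH-eudesm-11(13)-en-12,6α-olide | C=C1[C@@H]2CC[C@@]3(C)CCC(=O)[C@@H](C)[C@@H]3[C@H]2OC1=O
F8 | step 3 | 11β,13-dihydroxy-3-oxo-4βH,5αH-eudesman-12,6α-olide | OC[C@@]1(O)[C@@H]2CC[C@@]3(C)CCC(=O)[C@@H](C)[C@@H]3[C@H]2OC1=O
F9 | step 3 | 13-acetoxy-11β-hydroxy-3-oxo-4βH,5αH-eudesman-12,6α-olide | CC(=O)OC[C@@]1(O)[C@@H]2CC[C@@]3(C)CCC(=O)[C@@H](C)[C@@H]3[C@H]2OC1=O
F10 | step 8 | 13-acetoxy-3α-hydroxygermacra-1(10)E,4E,7(11)-trien-12,6α-olide | CC(=O)OCC1=C2CC/C(C)=C/C[C@@H](O)/C(C)=C/[C@H]2OC1=O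
A1 | alternative 1 | C5–C6 seco precursor: methyl ester at C12 cis to the C6 formyl group on C7=C11, (E)-vinyl iodide at C5, 1β,10α-epoxide, 3β,13-diacetate | COC(=O)/C(COC(C)=O)=C(C=O)/CC[C@@]1(C)O[C@@H]1C[C@H](OC(C)=O)/C(C)=C/I
A2 | alternative 2 | trans-3-methyl-6-(prop-1-en-2-yl)-1-vinylcyclohex-2-en-1-ol (vinyl trans to isopropenyl) | C=C[C@]1(O)C=C(C)CC[C@H]1C(C)=C
A3 | alternative 2 | (2Z,6E)-3,7-dimethylcyclodeca-2,6-dien-1-one | O=C1CCC/C(C)=C/CC/C(C)=C\1
A4 | alternative 3 | (+)-costunolide (germacra-1(10)E,4E,11(13)-trien-12,6α-olide) | C=C1[C@@H]2CC/C(C)=C/CC/C(C)=C/[C@H]2OC1=O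
A5 | alternative 3 | 3β-acetoxycostunolide | C=C1[C@@H]2CC/C(C)=C/C[C@H](OC(C)=O)/C(C)=C/[C@H]2OC1=O
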